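**Retrosynthetic overview**
- Target ⇒ one acidolysis removes four Boc groups and the phenol tert-butyl ether; the two amide C–N bonds then disconnect to one diacid core and two molecules of N,N'-di-Boc-agmatine.
- Diacid ⇒ dimethyl ester; the cinnamate arm disconnects at the aryl–vinyl bond (Heck) to a 5-bromo-2-aryl-2,3-dihydrobenzofuran-3-carboxylate and methyl acrylate.
- Dihydrofuran ring (C2–C3 bond) ⇒ enantioselective rhodium-carbene 1,5 C–H insertion of an aryldiazoacetate into a benzylic ether C–H bond (sets C2), then epimerisation of C3 to trans.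
- Diazo ester ⇒ diazo transfer onto the aryl acetate ⇒ Mitsunobu ether from methyl 2-(5-bromo-2-hydroxyphenyl)acetate and 4-tert-butoxybenzyl alcohol.
- Ring order: both benzene rings are bought; the dihydrofuran ring is the only ring formed (step 3).

Assumption: compounds 1, 2, 7 and 11 are bought as catalogue items, and the bis-guanidine target is isolated as its bis(trifluoroacetate) salt, the SMILES showing its neutral form.

**Route**

Step 1
Reactants: 1 methyl 2-(5-bromo-2-hydroxyphenyl)acetate; 2 (4-tert-butoxyphenyl)methanol (4-tert-butoxybenzyl alcohol)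
Product: 3 methyl 2-{5-bromo-2-[(4-tert-butoxyphenyl)methoxy]phenyl}acetate
Conditions: PPh3 (1.2 equiv), DIAD (1.2 equiv), THF, 0 °C to rt
Reagents that add atoms: none
Why: Mitsunobu etherification alkylates the acidic phenol with the activated primary benzylic alcohol under neutral conditions, which avoids lactonisation of the hydroxyphenylacetate and needs no benzylic halide; no stereocentre is formed.

Step 2
Reactants: 3 methyl 2-{5-bromo-2-[(4-tert-butoxyphenyl)methoxy]phenyl}acetate
Product: 4 methyl 2-{5-bromo-2-[(4-tert-butoxyphenyl)methoxy]phenyl}-2-diazoacetate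
Conditions: p-ABSA (1.3 equiv), DBU (1.5 equiv), MeCN, 0 °C to rt
Reagents that add atoms: 4-acetamidobenzenesulfonyl azide (p-ABSA), CC(=O)Nc1ccc(cc1)S(=O)(=O)N=[N+]=[N-]
Why: Regitz diazo transfer works because DBU deprotonates the aryl- and ester-activated CH2 and the enolate takes N2 from the sulfonyl azide, while the ether, bromide and tert-butyl ether are inert; no stereocentre is formed.

Step 3
Reactants: 4 methyl 2-{5-bromo-2-[(4-tert-butoxyphenyl)methoxy]phenyl}-2-diazoacetate
Product: 6 methyl (2R,3R)-5-bromo-2-(4-tert-butoxyphenyl)-2,3-dihydro-1-benzofuran-3-carboxylate (2,3-trans), via cis ester 5 (not isolated)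
Conditions: Rh2(S-PTTL)4 (dirhodium tetrakis[N-phthaloyl-(S)-tert-leucinate], 2 mol %), toluene, −60 °C; evaporate; then NaOMe (0.3 equiv), MeOH/THF, 0 °C to rt; recrystallise
Reagents that add atoms: none
Why: Enantioselective intramolecular 1,5 C–H insertion of the rhodium-bound donor/acceptor carbene into the benzylic ether C–H bond closes the dihydrofuran ring, the chiral carboxylate ligands fixing C2 as R in the kinetically formed cis ester (about 85–90% ee expected by analogy with closely related 5-bromo substrates, the mirror-image catalyst Rh2(R-PTTL)4 being used instead if the opposite sense is found), after which catalytic methoxide epimerises only the enolisable C3 to the thermodynamically favoured 2,3-trans (3R) ester and recrystallisation raises the ee.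

Step 4
Reactants: 6 methyl (2R,3R)-5-bromo-2-(4-tert-butoxyphenyl)-2,3-dihydro-1-benzofuran-3-carboxylate; 7 methyl acrylate (2 equiv)
Product: 8 methyl (2R,3R)-2-(4-tert-butoxyphenyl)-5-[(E)-3-methoxy-3-oxoprop-1-en-1-yl]-2,3-dihydro-1-benzofuran-3-carboxylate
Conditions: Pd(OAc)2 (5 mol %), P(o-tol)3 (12 mol %), Et3N (2.5 equiv), MeCN, 85 °C
Reagents that add atoms: none
Why: Mizoroki–Heck reaction, in which oxidative addition of the aryl bromide to zerovalent palladium, syn insertion of the acrylate and syn β-hydride elimination give only the E-cinnamate, while the weak amine base leaves the trans C2/C3 arrangement (already the thermodynamic one) unchanged.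

Step 5
Reactants: 8 methyl (2R,3R)-2-(4-tert-butoxyphenyl)-5-[(E)-3-methoxy-3-oxoprop-1-en-1-yl]-2,3-dihydro-1-benzofuran-3-carboxylate
Product: 10 (2R,3R)-2-(4-tert-butoxyphenyl)-5-[(E)-2-carboxyethenyl]-2,3-dihydro-1-benzofuran-3-carboxylic acid, via bis(trimethylstannyl) ester 9 (not isolated)
Conditions: Me3SnOH (10 equiv), ClCH2CH2Cl, 80 °C; then cold 0.5 M HCl work-up
Reagents that add atoms: trimethyltin hydroxide, C[Sn](C)(C)O
Why: Me3SnOH-mediated ester hydrolysis transfers hydroxide from tin under nearly neutral conditions, so both methyl esters are cleaved without forming the C3 ester enolate, which avoids the E1cB opening of the dihydrofuran that threatens NaOH or LiOH saponification of this ring system, and the aryl tert-butyl ether is untouched.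

Step 6
Reactants: 10 (2R,3R)-2-(4-tert-butoxyphenyl)-5-[(E)-2-carboxyethenyl]-2,3-dihydro-1-benzofuran-3-carboxylic acid; 11 1-(4-aminobutyl)-2,3-bis(tert-butoxycarbonyl)guanidine (N,N'-di-Boc-agmatine, 2.3 equiv)
Product: 13 (2R,3R)-N-{4-[2,3-bis(tert-butoxycarbonyl)guanidino]butyl}-5-[(E)-3-({4-[2,3-bis(tert-butoxycarbonyl)guanidino]butyl}amino)-3-oxoprop-1-en-1-yl]-2-(4-tert-butoxyphenyl)-2,3-dihydro-1-benzofuran-3-carboxamide, via bis(benzotriazol-1-yl) ester 12 (not isolated)
Conditions: DIC (2.4 equiv), HOBt (2.4 equiv), CH2Cl2/DMF, 0 °C, 30 min; then 11, 0 °C to rt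
Reagents that add atoms: none
Why: Carbodiimide/HOBt amide coupling without added base converts both acids into benzotriazolyl esters, which are aminolysed by the only nucleophilic nitrogen of 11 (the primary amine), the absence of base suppressing β-elimination at C3, whose trans configuration is in any case the thermodynamic one.

Step 7
Reactants: 13 (2R,3R)-N-{4-[2,3-bis(tert-butoxycarbonyl)guanidino]butyl}-5-[(E)-3-({4-[2,3-bis(tert-butoxycarbonyl)guanidino]butyl}amino)-3-oxoprop-1-en-1-yl]-2-(4-tert-butoxyphenyl)-2,3-dihydro-1-benzofuran-3-carboxamide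
Product: 14 (2R,3R)-N-(4-guanidinobutyl)-5-{(E)-3-[(4-guanidinobutyl)amino]-3-oxoprop-1-en-1-yl}-2-(4-hydroxyphenyl)-2,3-dihydro-1-benzofuran-3-carboxamide
Conditions: TFA/CH2Cl2/H2O (50:48:2), 0 °C to rt, 3 h, N2 sweep; reverse-phase HPLC (MeCN/H2O, 0.1% TFA)
Reagents that add atoms: none
Why: Acidolysis (SN1/E1 cleavage of the four tert-butyl carbamates and of the aryl tert-butyl ether) removes every protecting group in one operation, while the amides, the E-alkene and both stereocentres are unaffected because no base is present and the trans ring is the stable form.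

**Compound list**
1 | methyl 2-(5-bromo-2-hydroxyphenyl)acetate | COC(=O)Cc1cc(Br)ccc1O | starting material
2 | (4-tert-butoxyphenyl)methanol | CC(C)(C)Oc1ccc(CO)cc1 | starting material
3 | methyl 2-{5-bromo-2-[(4-tert-butoxyphenyl)methoxy]phenyl}acetate | COC(=O)Cc1cc(Br)ccc1OCc1ccc(OC(C)(C)C)cc1 | intermediate
4 | methyl 2-{5-bromo-2-[(4-tert-butoxyphenyl)methoxy]phenyl}-2-diazoacetate | COC(=O)C(=[N+]=[N-])c1cc(Br)ccc1OCc1ccc(OC(C)(C)C)cc1 | intermediate
5 | methyl (2R,3S)-5-bromo-2-(4-tert-butoxyphenyl)-2,3-dihydro-1-benzofuran-3-carboxylate (2,3-cis, not isolated) | Brc1ccc2c(c1)[C@H](C(=O)OC)[C@H](c1ccc(OC(C)(C)C)cc1)O2 | intermediate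
6 | methyl (2R,3R)-5-bromo-2-(4-tert-butoxyphenyl)-2,3-dihydro-1-benzofuran-3-carboxylate (2,3-trans) | Brc1ccc2c(c1)[C@@H](C(=O)OC)[C@H](c1ccc(OC(C)(C)C)cc1)O2 | intermediate
7 | methyl acrylate (methyl prop-2-enoate) | C=CC(=O)OC | starting material
8 | methyl (2R,3R)-2-(4-tert-butoxyphenyl)-5-[(E)-3-methoxy-3-oxoprop-1-en-1-yl]-2,3-dihydro-1-benzofuran-3-carboxylate | COC(=O)/C=C/c1ccc2c(c1)[C@@H](C(=O)OC)[C@H](c1ccc(OC(C)(C)C)cc1)O2 | intermediate
9 | bis(trimethylstannyl) ester of diacid 10 (not isolated) | C[Sn](C)(C)OC(=O)/C=C/c1ccc2c(c1)[C@@H](C(=O)O[Sn](C)(C)C)[C@H](c1ccc(OC(C)(C)C)cc1)O2 | intermediate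
10 | (2R,3R)-2-(4-tert-butoxyphenyl)-5-[(E)-2-carboxyethenyl]-2,3-dihydro-1-benzofuran-3-carboxylic acid | OC(=O)/C=C/c1ccc2c(c1)[C@@H](C(=O)O)[C@H](c1ccc(OC(C)(C)C)cc1)O2 | intermediate
11 | 1-(4-aminobutyl)-2,3-bis(tert-butoxycarbonyl)guanidine (N,N'-di-Boc-agmatine) | CC(C)(C)OC(=O)NC(=NC(=O)OC(C)(C)C)NCCCCN | starting material
12 | bis(1H-benzotriazol-1-yl) ester of diacid 10 (not isolated) | O=C(On1nnc2ccccc12)/C=C/c1ccc2c(c1)[C@@H](C(=O)On1nnc3ccccc13)[C@H](c1ccc(OC(C)(C)C)cc1)O2 | intermediate
13 | (2R,3R)-N-{4-[2,3-bis(tert-butoxycarbonyl)guanidino]butyl}-5-[(E)-3-({4-[2,3-bis(tert-butoxycarbonyl)guanidino]butyl}amino)-3-oxoprop-1-en-1-yl]-2-(4-tert-butoxyphenyl)-2,3-dihydro-1-benzofuran-3-carboxamide | CC(C)(C)OC(=O)NC(=NC(=O)OC(C)(C)C)NCCCCNC(=O)/C=C/c1ccc2c(c1)[C@@H](C(=O)NCCCCNC(=NC(=O)OC(C)(C)C)NC(=O)OC(C)(C)C)[C@H](c1ccc(OC(C)(C)C)cc1)O2 | intermediate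
14 | (2R,3R)-N-(4-guanidinobutyl)-5-{(E)-3-[(4-guanidinobutyl)amino]-3-oxoprop-1-en-1-yl}-2-(4-hydroxyphenyl)-2,3-dihydro-1-benzofuran-3-carboxamide | NC(N)=NCCCCNC(=O)/C=C/c1ccc2c(c1)[C@@H](C(=O)NCCCCN=C(N)N)[C@H](c1ccc(O)cc1)O2 | target

**Step count and risks**
Total step count: 7. Longest linear sequence: 7 steps (1 → 3 → 4 → 6 → 8 → 10 → 13 → 14).

The three steps most likely to fail are 3, 5 and 7.

Step 3 (enantioselectivity of the C–H insertion). The risk is an ee too low to upgrade by crystallisation. The fallback replaces asymmetric induction by resolution; it sets out from 4 and comes back at 6. Diazo ester 4 is decomposed with achiral Rh2(OAc)4 (1 mol %, CH2Cl2, rt). This gives the racemic cis ester, that is 5 together with its mirror image methyl (2S,3R)-5-bromo-2-(4-tert-butoxyphenyl)-2,3-dihydro-1-benzofuran-3-carboxylate F1. NaOMe in MeOH epimerises the mixture to the racemic trans ester, that is 6 together with methyl (2S,3S)-5-bromo-2-(4-tert-butoxyphenyl)-2,3-dihydro-1-benzofuran-3-carboxylate F2. Preparative chiral SFC (amylose tris(3,5-dimethylphenylcarbamate) phase, CO2/MeOH) separates 6 from F2, and the absolute configuration is confirmed by anomalous-dispersion X-ray on the bromide.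

Step 5 (double ester cleavage without opening the dihydrofuran). The risk is slow hydrolysis of the cinnamate or partial elimination at C3. The fallback exchanges hydrolysis for a redox detour, so that no ester is ever treated with a hydroxide source; it sets out from 8 and comes back at 10. i-Bu2AlH (5 equiv, CH2Cl2, −78 °C) reduces both esters to (E)-3-[(2R,3S)-2-(4-tert-butoxyphenyl)-3-(hydroxymethyl)-2,3-dihydro-1-benzofuran-5-yl]prop-2-en-1-ol F3; the C3 descriptor changes only through ligand priorities. Dess–Martin periodinane buffered with NaHCO3 (CH2Cl2, 0 °C) gives (2R,3R)-2-(4-tert-butoxyphenyl)-5-[(E)-3-oxoprop-1-en-1-yl]-2,3-dihydro-1-benzofuran-3-carbaldehyde F4. F4 is used at once, cold, in a Pinnick oxidation (NaClO2, NaH2PO4, 2-methylbut-2-ene, t-BuOH/H2O, 0 °C), which gives diacid 10 under mildly acidic conditions.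

Step 7 (global acidolysis on the final bis-guanidine). The risks are tert-butylation of the electron-rich phenol rings by the five tert-butyl cations released, acid-promoted opening at the p-hydroxybenzylic C2–O bond, and losses on isolating a very polar salt. The fallback is an end game without guanidine protection, in which the finished molecule never meets strong acid; it sets out from 10 and comes back at 14. TFA/CH2Cl2 on 10 frees the phenol at the stage of a robust, crystallisable acid, giving (2R,3R)-5-[(E)-2-carboxyethenyl]-2-(4-hydroxyphenyl)-2,3-dihydro-1-benzofuran-3-carboxylic acid F5. DIC and N-hydroxysuccinimide in DMF convert F5 into bis(2,5-dioxopyrrolidin-1-yl) ester F6. F6 is treated with commercial agmatine sulfate (agmatine: NCCCCN=C(N)N; its guanidinium is protonated and unreactive) and NaHCO3 in DMF/H2O, so that only the primary amine is acylated, and reverse-phase HPLC gives 14 directly.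

**Further compounds**
F1 | step 3 | methyl (2S,3R)-5-bromo-2-(4-tert-butoxyphenyl)-2,3-dihydro-1-benzofuran-3-carboxylate (enantiomer of 5) | Brc1ccc2c(c1)[C@@H](C(=O)OC)[C@@H](c1ccc(OC(C)(C)C)cc1)O2
F2 | step 3 | methyl (2S,3S)-5-bromo-2-(4-tert-butoxyphenyl)-2,3-dihydro-1-benzofuran-3-carboxylate (enantiomer of 6) | Brc1ccc2c(c1)[C@H](C(=O)OC)[C@@H](c1ccc(OC(C)(C)C)cc1)O2
F3 | step 5 | (E)-3-[(2R,3S)-2-(4-tert-butoxyphenyl)-3-(hydroxymethyl)-2,3-dihydro-1-benzofuran-5-yl]prop-2-en-1-ol | OC/C=C/c1ccc2c(c1)[C@@H](CO)[C@H](c1ccc(OC(C)(C)C)cc1)O2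
F4 | step 5 | (2R,3R)-2-(4-tert-butoxyphenyl)-5-[(E)-3-oxoprop-1-en-1-yl]-2,3-dihydro-1-benzofuran-3-carbaldehyde | O=C/C=C/c1ccc2c(c1)[C@@H](C=O)[C@H](c1ccc(OC(C)(C)C)cc1)O2
F5 | step 7 | (2R,3R)-5-[(E)-2-carboxyethenyl]-2-(4-hydroxyphenyl)-2,3-dihydro-1-benzofuran-3-carboxylic acid | OC(=O)/C=C/c1ccc2c(c1)[C@@H](C(=O)O)[C@H](c1ccc(O)cc1)O2
F6 | step 7 | bis(2,5-dioxopyrrolidin-1-yl) ester of F5 | O=C(ON1C(=O)CCC1=O)/C=C/c1ccc2c(c1)[C@@H](C(=O)ON1C(=O)CCC1=O)[C@H](c1ccc(O)cc1)O2
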